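**Retrosynthetic overview**

1. Rings are lettered A–G along the chain from the phloroglucinol end, each numbered from its first carbon in the SMILES string. Ring A carries OH on C1, C3 and C5 and the ether oxygen to ring B on C4, between the C3 and C5 hydroxyls. Its six carbons are those of a methyl 4-aryloxy-3,5-dioxohexanoate, so it is cut at C1–C6 (Claisen), then C1–C2 (carboxylation) and the sp3 C4–O bond (phenoxide plus 3-chloropentane-2,4-dione); the doubly flanked A–B ether is never made by aryl–oxygen coupling.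
2. In the per-methylated B–G hexamer, the 2,6-dimethoxyphenol oxygens of rings B and D are joined to C1 of rings C and E through ortho-halobenzaldehydes (Ullmann coupling, SNAr). Baeyer–Villiger oxidation then turns each formyl group into the C6 hydroxyl of ring C or E.
3. These hindered C6 phenols are arylated (Ullmann) by the unflanked C1 bromides of rings D and F. The F–G ether comes from a Chan–Lam coupling, and the ring B C1 hydroxyl is introduced last by C–H borylation/oxidation at the only unflanked aromatic C–H.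
4. Rings B–G are bought as benzenes; ring A is the only ring formed (step 14), and BBr3 then cleaves the fourteen methyl ethers.

Key step: step 14

Remark on the chemistry: the target has no stereocentre; C4 of keto ester 23 is an enolisable, configurationally labile centre, so 23 is carried as the racemate (tautomer mixture) and this centre disappears on aromatisation.

**Route**

Step 1
Reactants: 1 5-bromo-1,2,3-trimethoxybenzene
Product: 2 6-bromo-2,3,4-trimethoxybenzaldehyde
Conditions: Cl2CHOMe (1.3 equiv), TiCl4 (2.2 equiv), CH2Cl2, −10 → 0 °C; ice-water work-up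
Reagents that add atoms: dichloromethyl methyl ether COC(Cl)Cl (formyl carbon); water O (formyl oxygen)
Why: Rieche formylation; the two free positions of 1 are equivalent and each lies ortho and para to a methoxy group, so a single aldehyde should form.

Step 2
Reactants: 2 6-bromo-2,3,4-trimethoxybenzaldehyde; 3 2,6-dimethoxyphenol
Product: 4 6-(2,6-dimethoxyphenoxy)-2,3,4-trimethoxybenzaldehyde (rings B–C)
Conditions: CuI (10 mol%), picolinic acid (20 mol%), K3PO4 (2 equiv), DMSO, 90 °C, argon
Reagents that add atoms: none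
Why: Ullmann-type copper-catalysed O-arylation, in which the ortho-formyl group activates the C–Br bond and the picolinic acid system is suited to 2,6-disubstituted phenols, so the B–C ether should form at ring C C1.

Step 3
Reactants: 4 6-(2,6-dimethoxyphenoxy)-2,3,4-trimethoxybenzaldehyde
Product: 6 6-(2,6-dimethoxyphenoxy)-2,3,4-trimethoxyphenol, via aryl formate 5 (not isolated)
Conditions: mCPBA (1.3 equiv), CH2Cl2, 0 → 25 °C; then K2CO3 (0.2 equiv), MeOH, 25 °C
Reagents that add atoms: meta-chloroperoxybenzoic acid OOC(=O)c1cccc(Cl)c1 (phenol oxygen)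
Why: Baeyer–Villiger (Dakin-type) oxidation, in which the aryl group bearing ortho and para oxygen donors migrates in preference to hydrogen, followed by methanolysis of the formate to the ring C C6 phenol.

Step 4
Reactants: 7 1-fluoro-3,5-dimethoxybenzene
Product: 9 2-fluoro-4,6-dimethoxybenzaldehyde, via aryl iminium chloride 8 (not isolated)
Conditions: POCl3 (1.5 equiv), DMF, 0 → 70 °C; then H2O, 0 → 25 °C
Reagents that add atoms: N,N-dimethylformamide CN(C)C=O (formyl carbon); water O (formyl oxygen)
Why: Vilsmeier–Haack formylation, expected mainly at the carbon between fluorine and a methoxy group (ortho and para to the two methoxy groups) and not at the more crowded carbon between both methoxy groups; any regioisomer would be removed by crystallisation.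

Step 5
Reactants: 9 2-fluoro-4,6-dimethoxybenzaldehyde; 10 4-bromo-2,6-dimethoxyphenol
Product: 11 2-(4-bromo-2,6-dimethoxyphenoxy)-4,6-dimethoxybenzaldehyde (rings D–E)
Conditions: Cs2CO3 (1.5 equiv), DMSO, 120 °C, argon
Reagents that add atoms: none
Why: SNAr (addition–elimination) at the fluorine-bearing carbon, which is activated by the ortho-formyl group and has both methoxy groups meta to it, while the aryl bromide of 10 is inert in the absence of copper.

Step 6
Reactants: 6 6-(2,6-dimethoxyphenoxy)-2,3,4-trimethoxyphenol; 11 2-(4-bromo-2,6-dimethoxyphenoxy)-4,6-dimethoxybenzaldehyde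
Product: 12 2-{4-[6-(2,6-dimethoxyphenoxy)-2,3,4-trimethoxyphenoxy]-2,6-dimethoxyphenoxy}-4,6-dimethoxybenzaldehyde (rings B–E)
Conditions: CuI (20 mol%), picolinic acid (40 mol%), K3PO4 (2 equiv), DMSO, 100 °C, argon
Reagents that add atoms: none
Why: Ullmann-type copper-catalysed O-arylation with the favourable polarity, the hindered partner being the phenoxide and the bromide of ring D lying between two hydrogens; the non-enolisable aldehyde tolerates K3PO4.

Step 7
Reactants: 12 rings B–E aldehyde
Product: 14 2-{4-[6-(2,6-dimethoxyphenoxy)-2,3,4-trimethoxyphenoxy]-2,6-dimethoxyphenoxy}-4,6-dimethoxyphenol, via aryl formate 13 (not isolated)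
Conditions: mCPBA (1.3 equiv), CH2Cl2, 0 → 25 °C; then K2CO3 (0.2 equiv), MeOH, 25 °C
Reagents that add atoms: meta-chloroperoxybenzoic acid OOC(=O)c1cccc(Cl)c1 (phenol oxygen)
Why: Baeyer–Villiger (Dakin-type) oxidation of a 2-aryloxy-4,6-dimethoxybenzaldehyde, whose electron-rich aryl group migrates readily, then formate methanolysis to the ring E C6 phenol.

Step 8
Reactants: 10 4-bromo-2,6-dimethoxyphenol; 15 (3,4,5-trimethoxyphenyl)boronic acid
Product: 16 5-bromo-1,3-dimethoxy-2-(3,4,5-trimethoxyphenoxy)benzene (rings F–G)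
Conditions: Cu(OAc)2 (1.0 equiv, reoxidised by air), pyridine (5 equiv), 4 Å molecular sieves, CH2Cl2, dry air, 25 °C; 15 (2.5 equiv)
Reagents that add atoms: none
Why: Chan–Lam–Evans oxidative O-arylation at divalent copper, which accepts di-ortho-substituted phenols at room temperature and leaves the C–Br bond untouched because no oxidative addition to the halide occurs.

Step 9
Reactants: 14 rings B–E phenol; 16 5-bromo-1,3-dimethoxy-2-(3,4,5-trimethoxyphenoxy)benzene
Product: 17 per-methylated rings B–G hexamer with hydrogen at ring B C1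
Conditions: CuI (20 mol%), picolinic acid (40 mol%), K3PO4 (2 equiv), DMSO, 110 °C, argon
Reagents that add atoms: none
Why: Ullmann-type copper-catalysed O-arylation of the ring E C6 phenoxide by the unflanked ring F bromide, the same reaction class and polarity as step 6.

Step 10
Reactants: 17 per-methylated rings B–G hexamer
Product: 18 ring B C1 pinacol boronate of the hexamer
Conditions: [Ir(OMe)(cod)]2 (3 mol%), 4,4′-di-tert-butyl-2,2′-bipyridine (6 mol%), B2pin2 (1.5 equiv), THF, 80 °C
Reagents that add atoms: bis(pinacolato)diboron CC1(C)OB(OC1(C)C)B1OC(C)(C)C(C)(C)O1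
Why: sterically governed iridium-catalysed aromatic C–H borylation; the C–H para to the ether oxygen of ring B is the only aromatic C–H of 17 without an ortho substituent, all others being ortho to at least one oxygen substituent.

Step 11
Reactants: 18 ring B C1 pinacol boronate
Product: 19 per-methylated rings B–G hexamer phenol (OH at ring B C1)
Conditions: 30% H2O2, NaOH (1 equiv), THF/H2O, 0 °C
Reagents that add atoms: hydrogen peroxide OO
Why: oxidation of the arylboronate by 1,2-migration of the aryl group from boron to oxygen, which places the hydroxyl exactly at the borylated carbon.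

Step 12
Reactants: 19 hexamer phenol; 20 3-chloropentane-2,4-dione
Product: 21 3-(hexamer-oxy)pentane-2,4-dione
Conditions: K2CO3 (1.5 equiv), acetone, 56 °C
Reagents that add atoms: none
Why: SN2 O-alkylation of an unhindered phenoxide (two ortho hydrogens) by the α-chloro-1,3-diketone, a known route to 3-aryloxypentane-2,4-diones.

Step 13
Reactants: 21 3-(hexamer-oxy)pentane-2,4-dione; 22 dimethyl carbonate
Product: 23 methyl 4-(hexamer-oxy)-3,5-dioxohexanoate (racemic at C4)
Conditions: LiN(iPr)2 (3.2 equiv), THF, −78 → −20 °C; then (MeO)2CO (1.2 equiv), −78 → 0 °C; aq. HCl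
Reagents that add atoms: none
Why: Claisen-type C-carboxylation of a 1,3-diketone dianion at its terminal carbon, the more reactive of the two anionic sites; the two methyl groups of 21 are equivalent and the third equivalent of base absorbs the more acidic product.

Step 14
Reactants: 23 methyl 4-(hexamer-oxy)-3,5-dioxohexanoate
Product: 24 2-(hexamer-oxy)benzene-1,3,5-triol (ring A free, rings B–G per-methylated)
Conditions: KOt-Bu (5 equiv), THF, slow addition of 23 at 0 °C, then 66 °C, argon; aq. HCl
Reagents that add atoms: none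
Why: Intramolecular Claisen (Dieckmann-type) condensation: excess tert-butoxide holds 23 as its C2,C4-dianion, proton exchange through tert-butanol gives the tautomeric polyanion with the charge on the C6 methyl carbon and C2 protonated, and this carbanion adds to the C1 ester carbonyl, after which methoxide leaves and the cyclohexane-1,3,5-trione enolises to the aromatic triolate. The closest known reactions are the base-mediated Claisen cyclisation of 3,5-dioxohexanoate esters to phloroglucinol, the flask counterpart of phloroglucinol synthase, and the closure of 5-oxohexanoates to cyclohexane-1,3-diones. Ring A closes through its C1–C6 bond in a 6-exo-trig mode, the ester carbonyl lying outside the new ring. No stereocentre is formed, and the labile C4 centre of 23 becomes an sp2 ring carbon. The step needs carbon acylation by C6 in preference to oxygen acylation by the C5 enolate oxygen (which would give a 2-pyranone): oxygen acylation runs from the singly deprotonated ester, which inverse addition to excess strong base keeps scarce, whereas the C6 carbanion is by far the most nucleophilic site of the polyanion and its product is withdrawn irreversibly as the aromatic trianion. The bulky, non-nucleophilic base also spares the 1,3-diketone from retro-Claisen cleavage, and the C4 aryloxy group sits on a carbon that takes no part in bond formation.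

Step 15
Reactants: 24 2-(hexamer-oxy)benzene-1,3,5-triol
Product: 25 CNP0351377.0 (target, nineteen free hydroxyls)
Conditions: BBr3 (40 equiv), CH2Cl2, −78 → 25 °C, argon; then MeOH, H2O, 0 °C
Reagents that add atoms: none
Why: Lewis-acid ether cleavage, bromide attacking the methyl carbon of each boron-complexed aryl methyl ether; the diaryl ether bonds offer no sp3 carbon and should survive, and the ring A hydroxyls are only held as borates until hydrolysis.

**Compound list**

1 | 5-bromo-1,2,3-trimethoxybenzene | Brc1cc(OC)c(OC)c(OC)c1 | starting material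
2 | 6-bromo-2,3,4-trimethoxybenzaldehyde | Brc1cc(OC)c(OC)c(OC)c1C=O | intermediate
3 | 2,6-dimethoxyphenol | COc1cccc(OC)c1O | starting material
4 | 6-(2,6-dimethoxyphenoxy)-2,3,4-trimethoxybenzaldehyde | c1cc(OC)c(Oc2cc(OC)c(OC)c(OC)c2C=O)c(OC)c1 | intermediate
5 | 6-(2,6-dimethoxyphenoxy)-2,3,4-trimethoxyphenyl formate | c1cc(OC)c(Oc2cc(OC)c(OC)c(OC)c2OC=O)c(OC)c1 | intermediate
6 | 6-(2,6-dimethoxyphenoxy)-2,3,4-trimethoxyphenol | c1cc(OC)c(Oc2cc(OC)c(OC)c(OC)c2O)c(OC)c1 | intermediate
7 | 1-fluoro-3,5-dimethoxybenzene | Fc1cc(OC)cc(OC)c1 | starting material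
8 | N-[(2-fluoro-4,6-dimethoxyphenyl)methylidene]-N-methylmethanaminium chloride | Fc1cc(OC)cc(OC)c1C=[N+](C)C.[Cl-] | intermediate
9 | 2-fluoro-4,6-dimethoxybenzaldehyde | Fc1cc(OC)cc(OC)c1C=O | intermediate
10 | 4-bromo-2,6-dimethoxyphenol | Oc1c(OC)cc(Br)cc1OC | starting material
11 | 2-(4-bromo-2,6-dimethoxyphenoxy)-4,6-dimethoxybenzaldehyde | Brc1cc(OC)c(Oc2cc(OC)cc(OC)c2C=O)c(OC)c1 | intermediate
12 | 2-{4-[6-(2,6-dimethoxyphenoxy)-2,3,4-trimethoxyphenoxy]-2,6-dimethoxyphenoxy}-4,6-dimethoxybenzaldehyde | c1cc(OC)c(Oc2cc(OC)c(OC)c(OC)c2Oc2cc(OC)c(Oc3cc(OC)cc(OC)c3C=O)c(OC)c2)c(OC)c1 | intermediate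
13 | formate ester of phenol 14 | c1cc(OC)c(Oc2cc(OC)c(OC)c(OC)c2Oc2cc(OC)c(Oc3cc(OC)cc(OC)c3OC=O)c(OC)c2)c(OC)c1 | intermediate
14 | 2-{4-[6-(2,6-dimethoxyphenoxy)-2,3,4-trimethoxyphenoxy]-2,6-dimethoxyphenoxy}-4,6-dimethoxyphenol | c1cc(OC)c(Oc2cc(OC)c(OC)c(OC)c2Oc2cc(OC)c(Oc3cc(OC)cc(OC)c3O)c(OC)c2)c(OC)c1 | intermediate
15 | (3,4,5-trimethoxyphenyl)boronic acid | OB(O)c1cc(OC)c(OC)c(OC)c1 | starting material
16 | 5-bromo-1,3-dimethoxy-2-(3,4,5-trimethoxyphenoxy)benzene | Brc1cc(OC)c(Oc2cc(OC)c(OC)c(OC)c2)c(OC)c1 | intermediate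
17 | per-methylated rings B–G hexamer, hydrogen at ring B C1 | c1cc(OC)c(Oc2cc(OC)c(OC)c(OC)c2Oc2cc(OC)c(Oc3cc(OC)cc(OC)c3Oc3cc(OC)c(Oc4cc(OC)c(OC)c(OC)c4)c(OC)c3)c(OC)c2)c(OC)c1 | intermediate
18 | hexamer with 4,4,5,5-tetramethyl-1,3,2-dioxaborolan-2-yl at ring B C1 | CC1(C)OB(OC1(C)C)c1cc(OC)c(Oc2cc(OC)c(OC)c(OC)c2Oc2cc(OC)c(Oc3cc(OC)cc(OC)c3Oc3cc(OC)c(Oc4cc(OC)c(OC)c(OC)c4)c(OC)c3)c(OC)c2)c(OC)c1 | intermediate
19 | per-methylated rings B–G hexamer phenol (OH at ring B C1) | Oc1cc(OC)c(Oc2cc(OC)c(OC)c(OC)c2Oc2cc(OC)c(Oc3cc(OC)cc(OC)c3Oc3cc(OC)c(Oc4cc(OC)c(OC)c(OC)c4)c(OC)c3)c(OC)c2)c(OC)c1 | intermediate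
20 | 3-chloropentane-2,4-dione | CC(=O)C(Cl)C(C)=O | starting material
21 | 3-(hexamer-oxy)pentane-2,4-dione | CC(=O)C(Oc1cc(OC)c(Oc2cc(OC)c(OC)c(OC)c2Oc2cc(OC)c(Oc3cc(OC)cc(OC)c3Oc3cc(OC)c(Oc4cc(OC)c(OC)c(OC)c4)c(OC)c3)c(OC)c2)c(OC)c1)C(C)=O | intermediate
22 | dimethyl carbonate | COC(=O)OC | starting material
23 | methyl 4-(hexamer-oxy)-3,5-dioxohexanoate, racemic | CC(=O)C(Oc1cc(OC)c(Oc2cc(OC)c(OC)c(OC)c2Oc2cc(OC)c(Oc3cc(OC)cc(OC)c3Oc3cc(OC)c(Oc4cc(OC)c(OC)c(OC)c4)c(OC)c3)c(OC)c2)c(OC)c1)C(=O)CC(=O)OC | intermediate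
24 | 2-(hexamer-oxy)benzene-1,3,5-triol (ring A free, rings B–G per-methylated) | Oc1cc(O)c(Oc2cc(OC)c(Oc3cc(OC)c(OC)c(OC)c3Oc3cc(OC)c(Oc4cc(OC)cc(OC)c4Oc4cc(OC)c(Oc5cc(OC)c(OC)c(OC)c5)c(OC)c4)c(OC)c3)c(OC)c2)c(O)c1 | intermediate
25 | CNP0351377.0 | Oc1cc(O)c(Oc2cc(O)c(Oc3cc(O)c(O)c(O)c3Oc3cc(O)c(Oc4cc(O)cc(O)c4Oc4cc(O)c(Oc5cc(O)c(O)c(O)c5)c(O)c4)c(O)c3)c(O)c2)c(O)c1 | target

**Step count and risks**

Total step count: 15.
Longest linear sequence: 12 steps (1 → 2 → 4 → 6 → 12 → 14 → 17 → 18 → 19 → 21 → 23 → 24 → 25).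

Steps most likely to fail:

1. Step 14. What may go wrong: closure through oxygen, the C5 enolate oxygen being acylated by the ester to a 2-pyranone; or no closure, because enolisation at C2 deactivates the ester and the methyl carbanion is present only in a minute equilibrium share. The fallback sets out from 23 and returns at 24. The trianion of 23 (LiN(iPr)2, THF, −78 → 0 °C) would be carboxylated at C6 with dimethyl carbonate to give dimethyl 4-(hexamer-oxy)-3,5-dioxoheptanedioate F1. NaOMe in MeOH at reflux would then close ring A by a Dieckmann-type Claisen condensation in which the nucleophile is a malonate-type stabilised carbanion, giving methyl 3-(hexamer-oxy)-2,4,6-trihydroxybenzoate F2. Saponification with aq. KOH at 80 °C and acidification with warming would decarboxylate the phloroglucinolcarboxylic acid to 24.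

2. Step 9. What may go wrong: turnover at copper may be too slow for the doubly ortho-substituted tetramer phenoxide, so that protodebromination of 16 and oxidative decay of the electron-rich phenoxide at 110 °C take over. The fallback sets out from 16 and returns at 17. Bromine–lithium exchange (n-BuLi, THF, −78 °C), B(OiPr)3 and aq. HCl would give [3,5-dimethoxy-4-(3,4,5-trimethoxyphenoxy)phenyl]boronic acid F3. This would be coupled with phenol 14 under Chan–Lam–Evans conditions (Cu(OAc)2, pyridine, 4 Å molecular sieves, CH2Cl2, dry air, 25 °C), an oxidative room-temperature coupling that needs no oxidative addition.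

3. Step 13. What may go wrong: proton transfer from the more acidic product to unreacted dianion, double carboxylation, or methoxide-induced retro-Claisen loss of an acetyl group may erode conversion on the valuable late intermediate. The fallback sets out from 19 and returns at 23. Phenol 19 would be alkylated with methyl 4-chloro-3-oxobutanoate (K2CO3, acetone, 56 °C) to give methyl 4-(hexamer-oxy)-3-oxobutanoate F4. Its dianion (LiN(iPr)2, THF, −78 °C) would be acylated at C4 with N-methoxy-N-methylacetamide, the established acylation of β-keto ester dianions, to give 23.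

Further compounds
F1 | step 14 | dimethyl 4-(hexamer-oxy)-3,5-dioxoheptanedioate | COC(=O)CC(=O)C(Oc1cc(OC)c(Oc2cc(OC)c(OC)c(OC)c2Oc2cc(OC)c(Oc3cc(OC)cc(OC)c3Oc3cc(OC)c(Oc4cc(OC)c(OC)c(OC)c4)c(OC)c3)c(OC)c2)c(OC)c1)C(=O)CC(=O)OC
F2 | step 14 | methyl 3-(hexamer-oxy)-2,4,6-trihydroxybenzoate | COC(=O)c1c(O)cc(O)c(Oc2cc(OC)c(Oc3cc(OC)c(OC)c(OC)c3Oc3cc(OC)c(Oc4cc(OC)cc(OC)c4Oc4cc(OC)c(Oc5cc(OC)c(OC)c(OC)c5)c(OC)c4)c(OC)c3)c(OC)c2)c1O
F3 | step 9 | [3,5-dimethoxy-4-(3,4,5-trimethoxyphenoxy)phenyl]boronic acid | OB(O)c1cc(OC)c(Oc2cc(OC)c(OC)c(OC)c2)c(OC)c1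
F4 | step 13 | methyl 4-(hexamer-oxy)-3-oxobutanoate | COC(=O)CC(=O)COc1cc(OC)c(Oc2cc(OC)c(OC)c(OC)c2Oc2cc(OC)c(Oc3cc(OC)cc(OC)c3Oc3cc(OC)c(Oc4cc(OC)c(OC)c(OC)c4)c(OC)c3)c(OC)c2)c(OC)c1
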